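The 2,2-dimethylchroman ring is read as a hetero-Diels–Alder adduct: O1, C8a, C4a and the diaryl-substituted C4 form an ortho-quinone methide, and C3H2–C2(CH3)2 is 2-methylpropene. The key step ionises a protected benzhydrol that already joins both bibenzyl units, and a chiral phosphoric acid steers the [4+2] cycloaddition of the resulting ortho-quinone methide with isobutene, closing the pyran ring (C3–C4 and O1–C2) and setting the only stereocentre, C4, in one operation. Both aryl halves of the benzhydrol derive from one prenylated salicylaldehyde: one copy is converted into the chromene and lithiated, the other serves as the electrophile.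

Key step: step 9

Assumption: compounds 4, 11 and 14 are taken as catalogue reagents, and because the sense of induction of the phosphoric acid in step 9 cannot be predicted a priori, (R)-TRIP is written and its antipode would be used if it favoured the (S)-chroman.

Step 1
Reactants: 1 5-bromobenzene-1,3-diol; 2 chloromethyl methyl ether
Product: 3 1-bromo-3,5-bis(methoxymethoxy)benzene
Conditions: MOMCl (2.5 equiv), i-Pr2NEt, CH2Cl2, 0 °C to rt
Reagents that add atoms: chloromethyl methyl ether (2), COCCl
Why: Double O-alkylation of the phenols with the α-chloro ether (Williamson-type etherification) should give the bis-MOM ether, whose acetal oxygens later direct ortho-metalation.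

Step 2
Reactants: 3 1-bromo-3,5-bis(methoxymethoxy)benzene; 4 tert-butyldimethyl(4-vinylphenoxy)silane
Product: 6 tert-butyl{4-[2-(3,5-bis(methoxymethoxy)phenyl)ethyl]phenoxy}dimethylsilane, via alkylborane 5 (not isolated)
Conditions: 4, 9-BBN, THF, rt; then 3, Pd(dppf)Cl2 (3 mol %), anhydrous K3PO4, DMF, 60 °C
Reagents that add atoms: tert-butyldimethyl(4-vinylphenoxy)silane (4), C=Cc1ccc(O[Si](C)(C)C(C)(C)C)cc1
Why: Anti-Markovnikov hydroboration of the styrene followed by B-alkyl Suzuki–Miyaura coupling with the aryl bromide should form the bibenzyl CH2–CH2 link in one pot, the anhydrous phosphate sparing the base-labile aryl silyl ether.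

Step 3
Reactants: 6 tert-butyl{4-[2-(3,5-bis(methoxymethoxy)phenyl)ethyl]phenoxy}dimethylsilane; 7 N,N-dimethylformamide
Product: 9 4-{2-[4-(tert-butyldimethylsilyloxy)phenyl]ethyl}-2,6-bis(methoxymethoxy)benzaldehyde, via aryllithium 8 (not isolated)
Conditions: n-BuLi, TMEDA, THF, −20 to 0 °C; then DMF; aq. NH4Cl
Reagents that add atoms: N,N-dimethylformamide (7), CN(C)C=O
Why: Directed ortho-metalation should occur at the carbon flanked by both OMOM groups (cooperative direction; the silyl ether does not direct), and formylation of the aryllithium with DMF installs the aldehyde that later becomes C4 of both heterocycles.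

Step 4
Reactants: 9 4-{2-[4-(tert-butyldimethylsilyloxy)phenyl]ethyl}-2,6-bis(methoxymethoxy)benzaldehyde
Product: 10 4-{2-[4-(tert-butyldimethylsilyloxy)phenyl]ethyl}-2-hydroxy-6-(methoxymethoxy)benzaldehyde
Conditions: aq. HCl (3 M, 1.5 equiv), MeOH/THF, 0 °C to rt, stopped at mono-cleavage
Reagents that add atoms: none
Why: Acid-catalysed transacetalisation is fastest for a MOM ether ortho to the carbonyl and should stop after one cleavage because the freed phenol hydrogen-bonds to the aldehyde; the two MOM groups of 9 are equivalent by symmetry and the aryl silyl ether tolerates brief mild acid.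

Step 5
Reactants: 10 4-{2-[4-(tert-butyldimethylsilyloxy)phenyl]ethyl}-2-hydroxy-6-(methoxymethoxy)benzaldehyde; 11 tert-butyl 2-methylbut-3-en-2-yl carbonate
Product: 12 4-{2-[4-(tert-butyldimethylsilyloxy)phenyl]ethyl}-2-(methoxymethoxy)-6-[(2-methylbut-3-en-2-yl)oxy]benzaldehyde
Conditions: 11 (1.5 equiv), Pd(PPh3)4 (3 mol %), THF, 0 °C to rt
Reagents that add atoms: tert-butyl 2-methylbut-3-en-2-yl carbonate (11), C=CC(C)(C)OC(=O)OC(C)(C)C
Why: Tsuji–Trost O-allylation: zerovalent palladium ionises the tertiary carbonate with loss of CO2, and the acidic phenol should attack the 1,1-dimethyl-π-allyl complex at its more substituted terminus under kinetic control to give the tertiary aryl ether.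

Step 6
Reactants: 12 4-{2-[4-(tert-butyldimethylsilyloxy)phenyl]ethyl}-2-(methoxymethoxy)-6-[(2-methylbut-3-en-2-yl)oxy]benzaldehyde
Product: 13 4-{2-[4-(tert-butyldimethylsilyloxy)phenyl]ethyl}-2-hydroxy-6-(methoxymethoxy)-3-(3-methylbut-2-en-1-yl)benzaldehyde
Conditions: o-xylene, 140 °C
Reagents that add atoms: none
Why: Aromatic Claisen [3,3] rearrangement should transfer the allyl unit with transposition to the only free ortho carbon, giving the linear prenyl group next to the regenerated phenol, which is thereby distinguished from the MOM-protected oxygen.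

Step 7
Reactants: 13 4-{2-[4-(tert-butyldimethylsilyloxy)phenyl]ethyl}-2-hydroxy-6-(methoxymethoxy)-3-(3-methylbut-2-en-1-yl)benzaldehyde; 14 (2-methylprop-1-en-1-yl)magnesium bromide
Product: 17 tert-butyl{4-[2-(5-(methoxymethoxy)-2,2-dimethyl-8-(3-methylbut-2-en-1-yl)-2H-chromen-7-yl)ethyl]phenoxy}dimethylsilane, via allylic alcohol 15 (not isolated), via vinyl quinone methide 16 (not isolated)
Conditions: 14 (2.5 equiv), THF, 0 °C to rt; then AcOH, 50 °C
Reagents that add atoms: (2-methylprop-1-en-1-yl)magnesium bromide (14), CC(C)=C[Mg]Br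
Why: 1,2-Addition of the alkenyl Grignard reagent (one equivalent is consumed by the phenol) gives the allylic alcohol, which on mild acid should dehydrate to the vinylogous ortho-quinone methide and close by oxa-6π electrocyclisation to the 2,2-dimethyl-2H-chromene, only the free phenol oxygen being able to cyclise.

Step 8
Reactants: 17 tert-butyl{4-[2-(5-(methoxymethoxy)-2,2-dimethyl-8-(3-methylbut-2-en-1-yl)-2H-chromen-7-yl)ethyl]phenoxy}dimethylsilane; 13 4-{2-[4-(tert-butyldimethylsilyloxy)phenyl]ethyl}-2-hydroxy-6-(methoxymethoxy)-3-(3-methylbut-2-en-1-yl)benzaldehyde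
Product: 20 racemic benzhydrol [5-(methoxymethoxy)-2,2-dimethyl-8-prenyl-7-{2-[4-(TBSO)phenyl]ethyl}-2H-chromen-6-yl][2-hydroxy-6-(methoxymethoxy)-3-prenyl-4-{2-[4-(TBSO)phenyl]ethyl}phenyl]methanol, via aryllithium 18 (not isolated), via sodium phenoxide 19 (not isolated)
Conditions: 17 (1.3 equiv), s-BuLi, TMEDA, THF, −78 °C; separately 13, NaH, THF, 0 °C; combine at −78 °C, warm to 0 °C; aq. NH4Cl
Reagents that add atoms: none
Why: MOM-directed ortho-lithiation at C6, the only ring hydrogen of 17, gives the aryllithium, which should add to the aldehyde of the pre-formed phenoxide (1,2-addition of an aryllithium to an aldehyde) to give the tetra-ortho-substituted benzhydrol, whose racemic carbinol centre is erased in step 9.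

Step 9
Reactants: 20 racemic benzhydrol; 21 2-methylpropene (isobutene)
Product: 23 (4R)-protected chroman (the target with both ring 5-OH groups as MOM ethers and both 4-hydroxyphenyl groups as TBS ethers), via quinone methide 22 (not isolated)
Conditions: (R)-TRIP [(R)-3,3'-bis(2,4,6-triisopropylphenyl)-1,1'-binaphthyl-2,2'-diyl hydrogen phosphate] (10 mol %), isobutene (condensed, 30 equiv), 4 Å MS, toluene, sealed tube, 0 °C to rt
Reagents that add atoms: 2-methylpropene (21), CC(C)=C
Why: Proposed new method: the chiral phosphoric acid ionises the doubly benzylic alcohol of 20 to the ring B ortho-quinone methide 22, held as a hydrogen-bonded or ion-paired complex through the only free phenol oxygen, and isobutene adds as the 2π partner of an inverse-electron-demand oxa-[4+2] cycloaddition, its CH2 terminus to the electrophilic methide carbon and its tertiary carbon to oxygen (Markovnikov polarity), so that C3–C4 and O1–C2 form in one asynchronous event. The closest known reaction type is the chiral-phosphoric-acid-catalysed [4+2] cycloaddition of ortho-quinone methides generated in situ from ortho-hydroxybenzhydrols with styrenes and other alkenes, together with racemic cycloadditions of ortho-quinone methides with unactivated 1,1-disubstituted alkenes; a gaseous 1,1-dialkylethylene without a hydrogen-bonding handle has not been shown under enantiocontrol, hence the label. The pyran ring closes by the cycloaddition itself (oxa-Diels–Alder mode, in the stepwise limit a six-membered closure of the phenolic oxygen onto the tertiary cation). The single stereocentre C4 is set by the catalyst, whose phosphate bound at the quinone methide oxygen shields one face of the methide carbon while the ring A aryl group avoids the neighbouring OMOM group and so biases the exocyclic geometry. Regiochemistry is secured by the substrate, because the other ortho oxygens on ring A and ring B are MOM ethers and cannot close, and chemoselectivity over the internal prenyl and chromene alkenes by the large excess of isobutene at high dilution of 20.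

Step 10
Reactants: 23 (4R)-protected chroman
Product: 25 CNP0103951.1 as the (4R) enantiomer, via bis-MOM diphenol 24 (not isolated)
Conditions: TBAF (2.5 equiv), THF, 0 °C; then MeOH, aq. HCl (3 M), 35 °C
Reagents that add atoms: none
Why: Fluoride desilylation of the two aryl TBS ethers followed by acid-catalysed transacetalisation of the two MOM ethers should release all four phenols; C4 is not epimerisable under these conditions and neither prenyl group has a free ortho phenol that could cyclise.

Compound list
1 | 5-bromobenzene-1,3-diol | Oc1cc(O)cc(Br)c1 | starting material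
2 | chloromethyl methyl ether | COCCl | starting material
3 | 1-bromo-3,5-bis(methoxymethoxy)benzene | COCOc1cc(Br)cc(OCOC)c1 | intermediate
4 | tert-butyldimethyl(4-vinylphenoxy)silane | C=Cc1ccc(O[Si](C)(C)C(C)(C)C)cc1 | starting material
5 | 9-{2-[4-(tert-butyldimethylsilyloxy)phenyl]ethyl}-9-borabicyclo[3.3.1]nonane | CC(C)(C)[Si](C)(C)Oc1ccc(CCB2C3CCCC2CCC3)cc1 | intermediate
6 | tert-butyl{4-[2-(3,5-bis(methoxymethoxy)phenyl)ethyl]phenoxy}dimethylsilane | COCOc1cc(CCc2ccc(O[Si](C)(C)C(C)(C)C)cc2)cc(OCOC)c1 | intermediate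
7 | N,N-dimethylformamide | CN(C)C=O | starting material
8 | 2-lithio derivative of 6 (lithium between the two OMOM groups) | COCOc1cc(CCc2ccc(O[Si](C)(C)C(C)(C)C)cc2)cc(OCOC)c1[Li] | intermediate
9 | 4-{2-[4-(tert-butyldimethylsilyloxy)phenyl]ethyl}-2,6-bis(methoxymethoxy)benzaldehyde | COCOc1cc(CCc2ccc(O[Si](C)(C)C(C)(C)C)cc2)cc(OCOC)c1C=O | intermediate
10 | 4-{2-[4-(tert-butyldimethylsilyloxy)phenyl]ethyl}-2-hydroxy-6-(methoxymethoxy)benzaldehyde | COCOc1cc(CCc2ccc(O[Si](C)(C)C(C)(C)C)cc2)cc(O)c1C=O | intermediate
11 | tert-butyl 2-methylbut-3-en-2-yl carbonate | C=CC(C)(C)OC(=O)OC(C)(C)C | starting material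
12 | 4-{2-[4-(tert-butyldimethylsilyloxy)phenyl]ethyl}-2-(methoxymethoxy)-6-[(2-methylbut-3-en-2-yl)oxy]benzaldehyde | COCOc1cc(CCc2ccc(O[Si](C)(C)C(C)(C)C)cc2)cc(OC(C)(C)C=C)c1C=O | intermediate
13 | 4-{2-[4-(tert-butyldimethylsilyloxy)phenyl]ethyl}-2-hydroxy-6-(methoxymethoxy)-3-(3-methylbut-2-en-1-yl)benzaldehyde | COCOc1cc(CCc2ccc(O[Si](C)(C)C(C)(C)C)cc2)c(CC=C(C)C)c(O)c1C=O | intermediate
14 | (2-methylprop-1-en-1-yl)magnesium bromide | CC(C)=C[Mg]Br | starting material
15 | racemic 1-aryl-3-methylbut-2-en-1-ol from 13 (aryl = the ring of 13) | COCOc1cc(CCc2ccc(O[Si](C)(C)C(C)(C)C)cc2)c(CC=C(C)C)c(O)c1C(O)C=C(C)C | intermediate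
16 | vinylogous ortho-quinone methide from 15 (6-(3-methylbut-2-en-1-ylidene)cyclohexa-2,4-dien-1-one) | COCOC1=CC(CCc2ccc(O[Si](C)(C)C(C)(C)C)cc2)=C(CC=C(C)C)C(=O)C1=CC=C(C)C | intermediate
17 | tert-butyl{4-[2-(5-(methoxymethoxy)-2,2-dimethyl-8-(3-methylbut-2-en-1-yl)-2H-chromen-7-yl)ethyl]phenoxy}dimethylsilane | COCOc1cc(CCc2ccc(O[Si](C)(C)C(C)(C)C)cc2)c(CC=C(C)C)c2OC(C)(C)C=Cc12 | intermediate
18 | 6-lithio derivative of chromene 17 | COCOc1c([Li])c(CCc2ccc(O[Si](C)(C)C(C)(C)C)cc2)c(CC=C(C)C)c2OC(C)(C)C=Cc12 | intermediate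
19 | sodium phenoxide of 13 | COCOc1cc(CCc2ccc(O[Si](C)(C)C(C)(C)C)cc2)c(CC=C(C)C)c([O-])c1C=O.[Na+] | intermediate
20 | racemic benzhydrol: (chromen-6-yl of 17)(2-hydroxy-6-(methoxymethoxy)-3-prenyl-4-{2-[4-(TBSO)phenyl]ethyl}phenyl)methanol | COCOc1c(C(O)c3c(O)c(CC=C(C)C)c(CCc4ccc(O[Si](C)(C)C(C)(C)C)cc4)cc3OCOC)c(CCc2ccc(O[Si](C)(C)C(C)(C)C)cc2)c(CC=C(C)C)c2OC(C)(C)C=Cc12 | intermediate
21 | 2-methylpropene (isobutene) | CC(C)=C | starting material
22 | ring B ortho-quinone methide from 20 (exocyclic CH bearing the chromen-6-yl group) | COCOc1c(C=C3C(=O)C(CC=C(C)C)=C(CCc4ccc(O[Si](C)(C)C(C)(C)C)cc4)C=C3OCOC)c(CCc2ccc(O[Si](C)(C)C(C)(C)C)cc2)c(CC=C(C)C)c2OC(C)(C)C=Cc12 | intermediate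
23 | (4R)-4-aryl-2,2-dimethylchroman, the target with both ring 5-OH as MOM ethers and both 4-hydroxyphenyl OH as TBS ethers | CC(C)=CCc1c(CCc2ccc(O[Si](C)(C)C(C)(C)C)cc2)c([C@H]2CC(C)(C)Oc3c(CC=C(C)C)c(CCc4ccc(O[Si](C)(C)C(C)(C)C)cc4)cc(OCOC)c32)c(OCOC)c2c1OC(C)(C)C=C2 | intermediate
24 | (4R)-bis-MOM ether of the target with free 4-hydroxyphenyl groups | CC(C)=CCc1c(CCc2ccc(O)cc2)c([C@H]2CC(C)(C)Oc3c(CC=C(C)C)c(CCc4ccc(O)cc4)cc(OCOC)c32)c(OCOC)c2c1OC(C)(C)C=C2 | intermediate
25 | 6-[(4R)-5-hydroxy-7-[2-(4-hydroxyphenyl)ethyl]-2,2-dimethyl-8-(3-methylbut-2-en-1-yl)-3,4-dihydro-2H-chromen-4-yl]-7-[2-(4-hydroxyphenyl)ethyl]-2,2-dimethyl-8-(3-methylbut-2-en-1-yl)-2H-chromen-5-ol (CNP0103951.1) | CC(C)=CCc1c(CCc2ccc(O)cc2)c([C@H]2CC(C)(C)Oc3c(CC=C(C)C)c(CCc4ccc(O)cc4)cc(O)c32)c(O)c2c1OC(C)(C)C=C2 | target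

Total step count: 10. Longest linear sequence: 10 steps (1 to 10; the chromene half is made from 13 and re-joined with 13 in step 8).

Steps most likely to fail

Step 9 (proposed new method). Enantiofacial discrimination may be weak, since isobutene offers no hydrogen-bonding handle and the quinone methide can react through either exocyclic geometry. The cycloaddition at the hindered methide carbon may also be slow, which would allow intramolecular Friedel–Crafts capture of the benzhydryl cation by the neighbouring silyloxyphenethyl ring. The fallback uses known chemistry, sets out from 20 and comes back at 23. Compound 20 would be heated with excess isobutene and diphenyl phosphate (5 mol %) in toluene in a sealed tube at 60 °C, the established racemic ortho-quinone methide/alkene [4+2] cycloaddition, to give the racemic protected chroman F1. Preparative supercritical-fluid chromatography on an amylose tris(3,5-dimethylphenylcarbamate) phase would then separate 23 from the (S)-enantiomer F2, and 23 would continue in step 10.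

Step 8. Metalation may occur at the wrong site (the allylic-benzylic CH2 of the prenyl group, or a position on the silyloxyphenyl ring) instead of C6, and addition of the doubly ortho-substituted aryllithium to the hindered aldehyde may be sluggish. The fallback sets out from 10 and comes back at 18, and so at 20. Bromination of 10 with NBS in MeCN at 0 °C, para to the free phenol, would give the bromo aldehyde F3. The same Tsuji–Trost etherification with 11 (Pd(PPh3)4, THF) would give the tertiary allyl ether F4, Claisen rearrangement (o-xylene, 140 °C) the bromo salicylaldehyde F5, and addition of 14 followed by AcOH the bromochromene F6. Bromine–lithium exchange (t-BuLi, 2 equiv, THF, −78 °C) would then generate aryllithium 18 regiospecifically, to be added to 19 as in step 8.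

Step 10. The electron-rich chromene double bond may be protonated under the methanolic acid needed for MOM cleavage, leading to solvent addition or oligomerisation before the hindered acetals are gone. The fallback sets out from 23 and comes back at 25. Compound 23 would be treated with TMSOTf and 2,2'-bipyridyl in CH2Cl2 at 0 °C, a buffered, non-protic exchange of aryl MOM ethers for trimethylsilyl ethers, to give the tetrasilyl ether F7. All four silyl ethers would then be removed with TBAF/AcOH in THF at 0 °C to give 25.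

Further compounds
F1 | step 9 | racemic protected chroman (racemate of 23) | CC(C)=CCc1c(CCc2ccc(O[Si](C)(C)C(C)(C)C)cc2)c(C2CC(C)(C)Oc3c(CC=C(C)C)c(CCc4ccc(O[Si](C)(C)C(C)(C)C)cc4)cc(OCOC)c32)c(OCOC)c2c1OC(C)(C)C=C2
F2 | step 9 | (4S)-enantiomer of 23 | CC(C)=CCc1c(CCc2ccc(O[Si](C)(C)C(C)(C)C)cc2)c([C@@H]2CC(C)(C)Oc3c(CC=C(C)C)c(CCc4ccc(O[Si](C)(C)C(C)(C)C)cc4)cc(OCOC)c32)c(OCOC)c2c1OC(C)(C)C=C2
F3 | step 8 | 3-bromo-4-{2-[4-(tert-butyldimethylsilyloxy)phenyl]ethyl}-6-hydroxy-2-(methoxymethoxy)benzaldehyde | COCOc1c(Br)c(CCc2ccc(O[Si](C)(C)C(C)(C)C)cc2)cc(O)c1C=O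
F4 | step 8 | 3-bromo-4-{2-[4-(tert-butyldimethylsilyloxy)phenyl]ethyl}-2-(methoxymethoxy)-6-[(2-methylbut-3-en-2-yl)oxy]benzaldehyde | COCOc1c(Br)c(CCc2ccc(O[Si](C)(C)C(C)(C)C)cc2)cc(OC(C)(C)C=C)c1C=O
F5 | step 8 | 3-bromo-4-{2-[4-(tert-butyldimethylsilyloxy)phenyl]ethyl}-6-hydroxy-2-(methoxymethoxy)-5-(3-methylbut-2-en-1-yl)benzaldehyde | COCOc1c(Br)c(CCc2ccc(O[Si](C)(C)C(C)(C)C)cc2)c(CC=C(C)C)c(O)c1C=O
F6 | step 8 | 6-bromo derivative of chromene 17 | COCOc1c(Br)c(CCc2ccc(O[Si](C)(C)C(C)(C)C)cc2)c(CC=C(C)C)c2OC(C)(C)C=Cc12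
F7 | step 10 | (4R)-tetrasilyl ether of the target (ring 5-OH groups as TMS ethers, 4-hydroxyphenyl groups as TBS ethers) | CC(C)=CCc1c(CCc2ccc(O[Si](C)(C)C(C)(C)C)cc2)c([C@H]2CC(C)(C)Oc3c(CC=C(C)C)c(CCc4ccc(O[Si](C)(C)C(C)(C)C)cc4)cc(O[Si](C)(C)C)c32)c(O[Si](C)(C)C)c2c1OC(C)(C)C=C2
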